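The benzo ring, ring A, carries oxygen on the neighbouring carbons C7a and C7, so both oxygens are put in at once through an aryne whose triple bond joins these two atoms; the dihydrofuran ring B is thereby closed at the aryl–oxygen bond O1–C7a. A 5-bromo-2-fluorophenyl ring is lithiated at its only C–H next to fluorine and loses LiF; the tethered benzylic alkoxide closes ring B at C7a, and the aryllithium left at C7 is borylated and oxidized to the phenol. The precursor is an open-chain (1R,2S)-1,3-diol monosilyl ether from an Evans syn-aldol, which already holds both stereocentres. The C5 bromide survives the aryne step and later takes the acrylic acid by Heck coupling.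

Key step: step 5

Remark: benzofuran numbering is used (O1, C2, C3, C3a, C4–C7, C7a). The target is the trans (2R,3S) isomer. Compound 1 and (R)-4-benzyl-1,3-oxazolidin-2-one are assumed to be catalogue compounds.

Step 1
Reactants: 1 2-(5-bromo-2-fluorophenyl)acetic acid; 2 (R)-4-benzyl-1,3-oxazolidin-2-one
Product: 4 (R)-4-benzyl-3-[2-(5-bromo-2-fluorophenyl)acetyl]-1,3-oxazolidin-2-one, via mixed pivalic anhydride 3 (not isolated)
Conditions: PivCl, Et3N, THF, −20 °C; then LiCl, 2, −20 °C → rt
Reagents that add atoms: none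
Why: Mixed-anhydride N-acylation of an oxazolidinone: the LiCl-complexed auxiliary, deprotonated by Et3N, attacks the less hindered arylacetyl carbonyl of 3, so no strong base meets the acidic benzylic CH2 and no stereocentre is involved.

Step 2
Reactants: 4 (R)-4-benzyl-3-[2-(5-bromo-2-fluorophenyl)acetyl]-1,3-oxazolidin-2-one; 5 3,4-dimethoxybenzaldehyde
Product: 8 (R)-4-benzyl-3-[(2R,3R)-2-(5-bromo-2-fluorophenyl)-3-(3,4-dimethoxyphenyl)-3-hydroxypropanoyl]-1,3-oxazolidin-2-one, via Z-dibutylboron enolate 6 (not isolated), via dibutylboron aldolate 7 (not isolated)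
Conditions: Bu2BOTf, iPr2NEt, CH2Cl2, −78 → 0 °C; then 5, −78 → 0 °C; then pH 7 buffer, MeOH, 30% H2O2, 0 °C
Reagents that add atoms: none
Why: Evans boron syn-aldol reaction: soft enolization gives the Z-boron enolate 6, which adds to the aldehyde through a closed Zimmerman–Traxler chair with the auxiliary carbonyl turned away, so the (R)-benzyl group blocks one enolate face and the syn (2R,3R) adduct is expected, fixing the future C3 (enolate carbon) and C2 (carbinol carbon).

Step 3
Reactants: 8 (R)-4-benzyl-3-[(2R,3R)-2-(5-bromo-2-fluorophenyl)-3-(3,4-dimethoxyphenyl)-3-hydroxypropanoyl]-1,3-oxazolidin-2-one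
Product: 9 (1R,2S)-2-(5-bromo-2-fluorophenyl)-1-(3,4-dimethoxyphenyl)propane-1,3-diol
Conditions: LiBH4, MeOH (1 equiv), THF, 0 °C
Reagents that add atoms: none
Why: Reductive cleavage of an N-acyl oxazolidinone: LiBH4 reduces the exocyclic imide carbonyl to the primary alcohol at 0 °C, where retro-aldol cleavage and epimerization of the α-aryl centre should not compete, and the auxiliary is recovered.

Step 4
Reactants: 9 (1R,2S)-2-(5-bromo-2-fluorophenyl)-1-(3,4-dimethoxyphenyl)propane-1,3-diol
Product: 10 (1R,2S)-2-(5-bromo-2-fluorophenyl)-1-(3,4-dimethoxyphenyl)-3-[(triisopropylsilyl)oxy]propan-1-ol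
Conditions: TIPSCl (1.1 equiv), imidazole, DMF, 0 °C → rt
Reagents that add atoms: triisopropylsilyl chloride, CC(C)[Si](Cl)(C(C)C)C(C)C
Why: Selective silylation: the bulky TIPSCl should react with the primary hydroxyl far faster than with the hindered secondary benzylic one, and TIPS is chosen because it should neither be attacked by LiTMP nor migrate between the 1,3-oxygens in step 5.

Step 5
Reactants: 10 (1R,2S)-2-(5-bromo-2-fluorophenyl)-1-(3,4-dimethoxyphenyl)-3-[(triisopropylsilyl)oxy]propan-1-ol
Product: 14 (2R,3S)-5-bromo-2-(3,4-dimethoxyphenyl)-3-{[(triisopropylsilyl)oxy]methyl}-2,3-dihydro-1-benzofuran-7-ol, via aryne lithium alkoxide 11 (not isolated), via C7 aryllithium 12 (not isolated), via dimethyl arylboronate 13 (not isolated)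
Conditions: LiTMP (2.3 equiv, from 2,2,6,6-tetramethylpiperidine and n-BuLi), THF (0.02 M), −78 °C, then −78 → −30 °C; B(OMe)3, −78 °C → rt; then AcOH, 30% H2O2, 0 °C → rt
Reagents that add atoms: hydrogen peroxide, OO
Why: LiTMP should remove the hydroxyl proton and then the only ring A proton ortho to fluorine (lithium amides metalate 1-bromo-4-fluorobenzene next to fluorine at −78 °C and leave the bromide alone); on warming the 2-fluoroaryllithium expels LiF to give aryne 11, whose triple bond joins the future C7a and C7, the tethered benzylic lithium alkoxide adds to C7a, and the aryllithium 12 left at C7 is borylated to 13 and oxidized at the same carbon to the phenol. The closest known reaction types are the intramolecular capture of base-generated arynes by tethered alkoxides to give dihydrobenzofurans and chromans, the LiTMP-mediated nucleophile/electrophile 1,2-difunctionalization of arynes in which the adduct aryllithium is quenched by an electrophile, and the standard aryllithium → B(OMe)3 → H2O2 phenol synthesis. Ring B closes in the 5-exo-dig mode on the in-plane π bond of the aryne; the tether cannot reach C7, so oxygen goes to C7a and the electrophile to C7, and the polarization of the aryne agrees because the carbanion develops meta to the inductively withdrawing bromine and ortho to the new ether oxygen. No stereocentre is created: C2 and C3 are those of the aldol, none of their bonds is broken, and the syn diol therefore gives the trans (2R,3S) ring. The step needs chemoselectivity for the secondary alkoxide (the primary oxygen, which would close an isomeric five-membered ring, is blocked as the TIPS ether), regioselective metalation (only one C–H flanks fluorine, and bromine is not ortho to any lithiated carbon, so no second aryne can form), and survival of 12 until borylation (the hindered amine should protonate it only slowly below −30 °C, LiTMP adds to arynes sluggishly, and dilution suppresses biaryl formation).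

Step 6
Reactants: 14 (2R,3S)-5-bromo-2-(3,4-dimethoxyphenyl)-3-{[(triisopropylsilyl)oxy]methyl}-2,3-dihydro-1-benzofuran-7-ol; 15 acrylic acid
Product: 16 (E)-3-[(2R,3S)-2-(3,4-dimethoxyphenyl)-7-hydroxy-3-{[(triisopropylsilyl)oxy]methyl}-2,3-dihydro-1-benzofuran-5-yl]prop-2-enoic acid
Conditions: Pd(OAc)2 (5 mol %), P(o-tol)3 (10 mol %), Et3N, DMF, 100 °C; aqueous citric acid work-up
Reagents that add atoms: none
Why: Mizoroki–Heck reaction: zerovalent palladium formed from Pd(OAc)2 and the phosphine adds oxidatively to the unhindered C5–Br bond, and syn-carbopalladation of the acrylate followed by syn-β-hydride elimination should give the E-cinnamic acid while the phenol, the silyl ether and both stereocentres are untouched.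

Step 7
Reactants: 16 (E)-3-[(2R,3S)-2-(3,4-dimethoxyphenyl)-7-hydroxy-3-{[(triisopropylsilyl)oxy]methyl}-2,3-dihydro-1-benzofuran-5-yl]prop-2-enoic acid
Product: 17 (E)-3-[(2R,3S)-2-(3,4-dimethoxyphenyl)-7-hydroxy-3-(hydroxymethyl)-2,3-dihydro-1-benzofuran-5-yl]prop-2-enoic acid
Conditions: HF·pyridine, pyridine, THF, 0 °C → rt
Reagents that add atoms: none
Why: Fluoride-mediated desilylation: formation of the strong Si–F bond cleaves the primary TIPS ether under pyridine-buffered, mildly acidic conditions that should leave the benzylic aryl ether of ring B, the phenol and the E-acrylic acid unchanged.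

Compound list
1 | 2-(5-bromo-2-fluorophenyl)acetic acid | OC(=O)Cc1cc(Br)ccc1F | starting material
2 | (R)-4-benzyl-1,3-oxazolidin-2-one | O=C1N[C@H](Cc2ccccc2)CO1 | starting material
3 | 2-(5-bromo-2-fluorophenyl)acetic pivalic anhydride (formed in the flask) | CC(C)(C)C(=O)OC(=O)Cc1cc(Br)ccc1F | intermediate
4 | (R)-4-benzyl-3-[2-(5-bromo-2-fluorophenyl)acetyl]-1,3-oxazolidin-2-one | O=C(Cc1cc(Br)ccc1F)N1[C@H](Cc2ccccc2)COC1=O | intermediate
5 | 3,4-dimethoxybenzaldehyde | COc1ccc(C=O)cc1OC | starting material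
6 | Z-dibutylboron enolate of 4 (O–B and aryl cis; formed in the flask) | CCCCB(CCCC)O/C(=C\c1cc(Br)ccc1F)N1[C@H](Cc2ccccc2)COC1=O | intermediate
7 | O-dibutylboryl derivative of aldol 8 (formed in the flask) | O=C(N1[C@H](Cc2ccccc2)COC1=O)[C@H](c1cc(Br)ccc1F)[C@@H](OB(CCCC)CCCC)c1ccc(OC)c(OC)c1 | intermediate
8 | (R)-4-benzyl-3-[(2R,3R)-2-(5-bromo-2-fluorophenyl)-3-(3,4-dimethoxyphenyl)-3-hydroxypropanoyl]-1,3-oxazolidin-2-one (syn aldol) | O=C(N1[C@H](Cc2ccccc2)COC1=O)[C@H](c1cc(Br)ccc1F)[C@@H](O)c1ccc(OC)c(OC)c1 | intermediate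
9 | (1R,2S)-2-(5-bromo-2-fluorophenyl)-1-(3,4-dimethoxyphenyl)propane-1,3-diol | OC[C@H](c1cc(Br)ccc1F)[C@@H](O)c1ccc(OC)c(OC)c1 | intermediate
10 | (1R,2S)-2-(5-bromo-2-fluorophenyl)-1-(3,4-dimethoxyphenyl)-3-[(triisopropylsilyl)oxy]propan-1-ol | CC(C)[Si](C(C)C)(C(C)C)OC[C@H](c1cc(Br)ccc1F)[C@@H](O)c1ccc(OC)c(OC)c1 | intermediate
11 | lithium alkoxide of 10 after loss of HF: 5-bromo-1,2-didehydrobenzene bearing the side chain at C3 (formed in the flask) | CC(C)[Si](C(C)C)(C(C)C)OC[C@H](C1=CC(Br)=CC#C1)[C@@H](O[Li])c1ccc(OC)c(OC)c1 | intermediate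
12 | (2R,3S)-5-bromo-2-(3,4-dimethoxyphenyl)-7-lithio-3-{[(triisopropylsilyl)oxy]methyl}-2,3-dihydro-1-benzofuran (formed in the flask) | COc1ccc([C@@H]2Oc3c([Li])cc(Br)cc3[C@H]2CO[Si](C(C)C)(C(C)C)C(C)C)cc1OC | intermediate
13 | dimethyl [(2R,3S)-5-bromo-2-(3,4-dimethoxyphenyl)-3-{[(triisopropylsilyl)oxy]methyl}-2,3-dihydro-1-benzofuran-7-yl]boronate (formed in the flask) | COc1ccc([C@@H]2Oc3c(B(OC)OC)cc(Br)cc3[C@H]2CO[Si](C(C)C)(C(C)C)C(C)C)cc1OC | intermediate
14 | (2R,3S)-5-bromo-2-(3,4-dimethoxyphenyl)-3-{[(triisopropylsilyl)oxy]methyl}-2,3-dihydro-1-benzofuran-7-ol | COc1ccc([C@@H]2Oc3c(O)cc(Br)cc3[C@H]2CO[Si](C(C)C)(C(C)C)C(C)C)cc1OC | intermediate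
15 | acrylic acid | C=CC(=O)O | starting material
16 | (E)-3-[(2R,3S)-2-(3,4-dimethoxyphenyl)-7-hydroxy-3-{[(triisopropylsilyl)oxy]methyl}-2,3-dihydro-1-benzofuran-5-yl]prop-2-enoic acid | COc1ccc([C@@H]2Oc3c(O)cc(/C=C/C(=O)O)cc3[C@H]2CO[Si](C(C)C)(C(C)C)C(C)C)cc1OC | intermediate
17 | (E)-3-[(2R,3S)-2-(3,4-dimethoxyphenyl)-7-hydroxy-3-(hydroxymethyl)-2,3-dihydro-1-benzofuran-5-yl]prop-2-enoic acid | COc1ccc([C@@H]2Oc3c(O)cc(/C=C/C(=O)O)cc3[C@H]2CO)cc1OC | target

Total step count: 7
Longest linear sequence: 7 steps (1 → 17)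

Steps most likely to fail

Step 5. The aryllithium at C7 may be protonated by the tetramethylpiperidine before it meets the borate, so that ring B closes but the C7 oxygen is lost; amide addition to the aryne would lower the return further. The fallback sets out from 10 and comes back at 14, and separates ring closure from oxygenation. The same aryne cyclization is run with a deliberate proton quench (LiTMP, THF, −78 → 0 °C, then NH4Cl), which should give (2R,3S)-5-bromo-2-(3,4-dimethoxyphenyl)-3-{[(triisopropylsilyl)oxy]methyl}-2,3-dihydro-1-benzofuran F1. C7–H is the only ring A hydrogen whose neighbours are a hydrogen and the tied-back ring oxygen, so sterically controlled C–H borylation ([Ir(OMe)(cod)]2, 4,4'-di-tert-butyl-2,2'-bipyridine, B2pin2, THF, 80 °C) should give the 7-pinacolboronate, 2-[(2R,3S)-5-bromo-2-(3,4-dimethoxyphenyl)-3-{[(triisopropylsilyl)oxy]methyl}-2,3-dihydro-1-benzofuran-7-yl]-4,4,5,5-tetramethyl-1,3,2-dioxaborolane F2. Oxidation (NaBO3·4H2O, THF/H2O, rt) then leads to 14.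

Step 2. Enolization of the acidic arylacetyl imide may leak to the E-enolate, and the electron-rich benzylic aldolate may equilibrate by retro-aldol cleavage; either process erodes the syn/anti and facial selectivity. The fallback sets out from 1 and comes back at 9, and replaces the boron enolate by a chlorotitanium enolate of a thiazolidinethione. Acid 1 is coupled with (R)-4-benzyl-1,3-thiazolidine-2-thione (EDC·HCl, DMAP, CH2Cl2) to give (R)-3-[2-(5-bromo-2-fluorophenyl)acetyl]-4-benzyl-1,3-thiazolidine-2-thione F3. Soft enolization (TiCl4, iPr2NEt, N-methyl-2-pyrrolidinone, CH2Cl2, 0 °C) and addition of 5 at −78 °C through the non-chelated transition state should give the same syn sense, (2R,3R)-2-(5-bromo-2-fluorophenyl)-3-(3,4-dimethoxyphenyl)-3-hydroxy-1-[(R)-4-benzyl-2-thioxo-1,3-thiazolidin-3-yl]propan-1-one F4. This adduct is usually crystalline, so a minor isomer can be removed. NaBH4 (THF/EtOH, 0 °C) displaces the auxiliary directly and gives diol 9.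

Step 6. Oxidative addition into the electron-rich C5–Br bond may be slow, so that catalyst decay to palladium black or protodebromination wins, and the phenoxide and carboxylate may bind the metal. The fallback sets out from 14 and comes back at 16, and builds the acrylic acid by condensation. The phenol is deprotonated with MeLi and the bromide exchanged with t-BuLi (THF, −78 °C); quenching with DMF should give (2R,3S)-2-(3,4-dimethoxyphenyl)-7-hydroxy-3-{[(triisopropylsilyl)oxy]methyl}-2,3-dihydro-1-benzofuran-5-carbaldehyde F5. Knoevenagel–Doebner condensation with malonic acid (pyridine, piperidine cat., 90 °C) passes through the arylidenemalonic acid, 2-{[(2R,3S)-2-(3,4-dimethoxyphenyl)-7-hydroxy-3-{[(triisopropylsilyl)oxy]methyl}-2,3-dihydro-1-benzofuran-5-yl]methylidene}propanedioic acid F6, which decarboxylates in the flask to the E-acid 16.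

Further compounds
F1 | step 5 | (2R,3S)-5-bromo-2-(3,4-dimethoxyphenyl)-3-{[(triisopropylsilyl)oxy]methyl}-2,3-dihydro-1-benzofuran | COc1ccc([C@@H]2Oc3ccc(Br)cc3[C@H]2CO[Si](C(C)C)(C(C)C)C(C)C)cc1OC
F2 | step 5 | 2-[(2R,3S)-5-bromo-2-(3,4-dimethoxyphenyl)-3-{[(triisopropylsilyl)oxy]methyl}-2,3-dihydro-1-benzofuran-7-yl]-4,4,5,5-tetramethyl-1,3,2-dioxaborolane | COc1ccc([C@@H]2Oc3c(B4OC(C)(C)C(C)(C)O4)cc(Br)cc3[C@H]2CO[Si](C(C)C)(C(C)C)C(C)C)cc1OC
F3 | step 2 | (R)-3-[2-(5-bromo-2-fluorophenyl)acetyl]-4-benzyl-1,3-thiazolidine-2-thione | O=C(Cc1cc(Br)ccc1F)N1[C@H](Cc2ccccc2)CSC1=S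
F4 | step 2 | (2R,3R)-2-(5-bromo-2-fluorophenyl)-3-(3,4-dimethoxyphenyl)-3-hydroxy-1-[(R)-4-benzyl-2-thioxo-1,3-thiazolidin-3-yl]propan-1-one | O=C(N1[C@H](Cc2ccccc2)CSC1=S)[C@H](c1cc(Br)ccc1F)[C@@H](O)c1ccc(OC)c(OC)c1
F5 | step 6 | (2R,3S)-2-(3,4-dimethoxyphenyl)-7-hydroxy-3-{[(triisopropylsilyl)oxy]methyl}-2,3-dihydro-1-benzofuran-5-carbaldehyde | COc1ccc([C@@H]2Oc3c(O)cc(C=O)cc3[C@H]2CO[Si](C(C)C)(C(C)C)C(C)C)cc1OC
F6 | step 6 | 2-{[(2R,3S)-2-(3,4-dimethoxyphenyl)-7-hydroxy-3-{[(triisopropylsilyl)oxy]methyl}-2,3-dihydro-1-benzofuran-5-yl]methylidene}propanedioic acid | COc1ccc([C@@H]2Oc3c(O)cc(C=C(C(=O)O)C(=O)O)cc3[C@H]2CO[Si](C(C)C)(C(C)C)C(C)C)cc1OC
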